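(The rate constants were chosen freely, and the outcome is calculated.)

Per hour is the unit in which I set side by side the ways into and out of the dissolved gas of this flask.

    gas phase ⇌ dissolved gas, rate k1*(csat - [dissolved gas]) (k1 = 1.05 h⁻¹, csat = 200 mM)
    starting material + dissolved gas → target (k2 = 0.0644 M⁻¹ h⁻¹)
    dissolved gas + target → over-reacted product (k3 = 0.126 M⁻¹ h⁻¹)
    dissolved gas ⇌ dormant form (K4 = 223, k4 = 0.0748 h⁻¹)

starting material 3.0 M; gas phase 200 mM (held); time 20 h

- Monday's: doubling the transfer coefficient of step 1, all else as stated
- Tuesday's: doubling the saturation concentration of gas phase, all else as stated

- at the start none of the gas is dissolved
- run time (flask): 20 h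

* how much target there is at 20 h, in percent of the starting material charged
* concentration of dissolved gas in solution at 5.0 h, in percent of saturation
* the change that raises the amount of target at 20 h, in percent of the starting material charged most ("none" if none brings more than 2 percentage points) (Monday's / Tuesday's / none)
* amount of target at 20 h, in percent of the starting material charged, after Monday's

I took the starting material at its charge, so that making target became a pseudo-first-order loss of dissolved gas. Adding the forward step to dormant form gave the drain d, 0.268 h⁻¹. With the transfer coefficient 1.05 h⁻¹, the lifetime τ of dissolved gas, the reciprocal of transfer coefficient plus drain, came to 0.759 h, and I carried the holding fraction h, the transfer coefficient over transfer coefficient plus drain, which is the steady level of dissolved gas as a part of saturation, 79.7%. The time 5.0 h is 6.59 lifetimes, so I expected 79.6% by then. The level times the run less τ gave the integrated gas θ, 3.07 M·h, and the consecutive-reaction formula in θ gave 14.8%, or after Monday's 16.1%.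

Then I turned the question round. Saturation stands outside h, so in my reckoning Tuesday's doubled the level, whereas Monday's multiplied it by 1.11; with d held, that factor of mine nears doubling where the transfer coefficient is small against d, and here the transfer coefficient was 3.92 times d. For the formula to take Tuesday's gain away, the doubled θ had to lie beyond the target's peak at 10.9 M·h, but it stood at 6.14 M·h, so by the formula target was still rising there. I chose Tuesday's.

The forecast gave 14.7% (range 14% to 15.4%), 79.2%, Tuesday's and 16.1%, holding that "transfer is balanced by consumption and the almost one-way drain into the dormant form"; its figure for the dissolved gas lay slightly lower than my h.

The simulation gave 14.7%, 79.2%, Tuesday's with 7.4 percentage points against 1.4 points for Monday's, and 16.0%.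

In this flask at 8.72 h, dissolved gas was made 0.997 times as fast as it was used up, each step taken net, and its use in making target ran 2.4 times the forward rate of its loss to dormant form; the level from h, 0.159 M, stands beside the 0.158 M of this flask at 10.0 h. The neighbour flask read at 2.0 d keeps the same h, which puts its target at 23.9%, and that flask stood at 23.8%.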